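**Retrosynthetic overview**

- C2–O last: the (2R)-carbinol is set by reagent-controlled (Davis) hydroxylation of the Z-enolate of the free 2,4-dihydroxyphenyl ketone.
- Key step: that ketone is released from 3-farnesyl-4,7-dihydroxycoumarin by lactone hydrolysis and decarboxylation, which destroys the heteroaromatic pyranone ring; the coumarin acts as a traceless, self-protecting β-keto-acid equivalent.
- C3–C1′: Tsuji–Trost farnesylation of 4,7-dihydroxycoumarin with (2E,6E)-farnesyl bromide, run in the same flask as the ring-opening.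
- The coumarin comes from resorcinol and malonic acid; acylation at one of the two equivalent positions breaks the C2v symmetry of resorcinol.
- Rings: the benzene ring is bought with resorcinol; the pyranone ring is built in step 1 and opened in step 2; no protecting groups.

Assumption: resorcinol, malonic acid, (2E,6E)-farnesyl bromide and both enantiomers of (camphorsulfonyl)oxaziridine are bought; the oxaziridine is a reagent and carries no compound number.

**Step 1**
Reactants: 1 resorcinol; 2 malonic acid
Product: 3 4,7-dihydroxy-2H-chromen-2-one (4,7-dihydroxycoumarin)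
Conditions: ZnCl2 (3 equiv), POCl3 (3 equiv), 65 °C, 30 h; ice-water work-up
Reagents that add atoms: malonic acid 2, OC(=O)CC(O)=O
Why: Friedel–Crafts C-acylation followed by lactonisation (Shah's 4-hydroxycoumarin synthesis), in which the activated malonic acid attacks para to one hydroxyl and the ortho hydroxyl closes the lactone, so the two equivalent positions of resorcinol are differentiated and only the 7-hydroxy isomer forms.

**Step 2**
Reactants: 3 4,7-dihydroxycoumarin; 4 (2E,6E)-farnesyl bromide
Product: 7 (4E,8E)-1-(2,4-dihydroxyphenyl)-5,9,13-trimethyltetradeca-4,8,12-trien-1-one, via ammoresinol 5 (not isolated), via ring-opened β-keto acid 6 (not isolated)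
Conditions: KOH (1.0 equiv), Pd(PPh3)4 (5 mol %), 4 (0.95 equiv), 1,4-dioxane/H2O 9:1, 50 °C, Ar; then 20% aq KOH, 100 °C, 8 h; then 1 M HCl to pH 3, 0 °C
Reagents that add atoms: (2E,6E)-farnesyl bromide 4, CC(C)=CCC/C(C)=C/CC/C(C)=C/CBr
Why: Tsuji–Trost allylation, in which the soft C3 carbon of the coumarin anion attacks the primary terminus of the farnesyl π-allyl complex of zerovalent palladium (any O-farnesyl ether is re-ionised and funnelled to the C-isomer, keeping the 2E olefin), followed in the same flask by lactone saponification and β-keto-acid decarboxylation (ketonic cleavage), which destroys the pyranone ring and releases the mono-alkylated ketone with both phenols free.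

**Step 3**
Reactants: 7 (4E,8E)-1-(2,4-dihydroxyphenyl)-5,9,13-trimethyltetradeca-4,8,12-trien-1-one
Product: 9 (2R,4E,8E)-1-(2,4-dihydroxyphenyl)-2-hydroxy-5,9,13-trimethyltetradeca-4,8,12-trien-1-one, via trisodium enolate 8 (not isolated)
Conditions: NaN(SiMe3)2 (3.5 equiv), THF, −78 to 0 °C, 1 h; then (−)-(2S,8aR)-(camphorsulfonyl)oxaziridine (1.3 equiv), THF, −78 °C, 2 h; saturated aq NH4Cl, −78 °C
Reagents that add atoms: (−)-(2S,8aR)-(camphorsulfonyl)oxaziridine, CC1(C)[C@H]2CC[C@@]13CS(=O)(=O)[N@@]4O[C@]34C2
Why: Davis asymmetric enolate hydroxylation, in which the Z sodium enolate 8 attacks the electrophilic oxygen of the oxaziridine in an open SN2-type transition state while the camphor framework shields one enolate face, so that, following the rule that the (2R,8aS) reagent gives (S)-carbinols from Z-enolates of aryl alkyl ketones, its (2S,8aR) enantiomer sets C2 as R.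

**Compound list**

1 | resorcinol (benzene-1,3-diol) | Oc1cccc(O)c1 | starting material
2 | malonic acid (propanedioic acid) | OC(=O)CC(O)=O | starting material
3 | 4,7-dihydroxy-2H-chromen-2-one (4,7-dihydroxycoumarin) | Oc1ccc2c(O)cc(=O)oc2c1 | intermediate
4 | (2E,6E)-1-bromo-3,7,11-trimethyldodeca-2,6,10-triene ((2E,6E)-farnesyl bromide) | CC(C)=CCC/C(C)=C/CC/C(C)=C/CBr | starting material
5 | 4,7-dihydroxy-3-[(2E,6E)-3,7,11-trimethyldodeca-2,6,10-trien-1-yl]-2H-chromen-2-one (ammoresinol; formed as its potassium salt) | CC(C)=CCC/C(C)=C/CC/C(C)=C/Cc1c(O)c2ccc(O)cc2oc1=O | intermediate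
6 | (4E,8E)-2-(2,4-dihydroxybenzoyl)-5,9,13-trimethyltetradeca-4,8,12-trienoic acid (racemic; formed as its potassium salt) | CC(C)=CCC/C(C)=C/CC/C(C)=C/CC(C(O)=O)C(=O)c1ccc(O)cc1O | intermediate
7 | (4E,8E)-1-(2,4-dihydroxyphenyl)-5,9,13-trimethyltetradeca-4,8,12-trien-1-one | CC(C)=CCC/C(C)=C/CC/C(C)=C/CCC(=O)c1ccc(O)cc1O | intermediate
8 | trisodium 4-[(1Z,4E,8E)-1-oxido-5,9,13-trimethyltetradeca-1,4,8,12-tetraen-1-yl]benzene-1,3-diolate | [Na+].[Na+].[Na+].CC(C)=CCC/C(C)=C/CC/C(C)=C/C/C=C(\[O-])c1ccc([O-])cc1[O-] | intermediate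
9 | (2R,4E,8E)-1-(2,4-dihydroxyphenyl)-2-hydroxy-5,9,13-trimethyltetradeca-4,8,12-trien-1-one | CC(C)=CCC/C(C)=C/CC/C(C)=C/C[C@@H](O)C(=O)c1ccc(O)cc1O | target

**Step count and risks**

Total step count: 3. Longest linear sequence: 3 steps (1 → 3 → 7 → 9); compounds 2 and 4 enter directly and need no steps of their own.

Steps most likely to fail, in order of risk:

Step 3. Two things are untested: whether the amide base fully enolises the electron-rich bis-phenoxide ketone, and whether the facial bias known for simple mono-anionic enolates holds for a chelated trianion. Low conversion or low ee are both possible. The fallback sets out from 7 and comes back at 9. Both phenols of 7 are capped (NaH, MOMCl, DMF, 0 °C) to give (4E,8E)-1-[2,4-bis(methoxymethoxy)phenyl]-5,9,13-trimethyltetradeca-4,8,12-trien-1-one F1. NaN(SiMe3)2 (1.2 equiv, THF, −78 °C) then gives sodium (1Z,4E,8E)-1-[2,4-bis(methoxymethoxy)phenyl]-5,9,13-trimethyltetradeca-1,4,8,12-tetraen-1-olate F2, a mono-anionic aryl alkyl ketone enolate of the kind for which about 95% ee is documented. The same oxaziridine converts it into (2R,4E,8E)-1-[2,4-bis(methoxymethoxy)phenyl]-2-hydroxy-5,9,13-trimethyltetradeca-4,8,12-trien-1-one F3. HCl (0.1 M in MeOH, 25 °C) removes both acetals and returns 9.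

Step 2. The palladium stage can give 3,3-bis-farnesylation, residual O-alkylation, or partial loss of the 2E geometry through the π-allyl intermediate. The doubly deprotonated coumarin may also resist hydroxide, so the ring-opening could stall. The fallback sets out from 1 and comes back at 7, with no coumarin and no palladium. Nencki acylation of 1 (AcOH, ZnCl2, 140 °C) gives 1-(2,4-dihydroxyphenyl)ethan-1-one F4. LiN(SiMe3)2 (3.3 equiv, THF, −78 to −10 °C) turns it into trilithium 4-(1-oxidoethenyl)benzene-1,3-diolate F5. Its carbon terminus is alkylated by 4 (−78 to 0 °C) to give 7 directly.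

Step 1. The product can condense with a second malonic acid to a pyranocoumarin, and phosphorylated phenols can lower the yield. The fallback sets out from 1 and comes back at 3, separating the two bond formations. Compound 1 (2 equiv) is O-acylated by Meldrum's acid (toluene, 100 °C) to give 3-(3-hydroxyphenoxy)-3-oxopropanoic acid F6. Intramolecular Friedel–Crafts acylation in P2O5/MeSO3H (70 °C) then closes the ring para to the free hydroxyl to give 3.

**Further compounds**

F1 | step 3 | (4E,8E)-1-[2,4-bis(methoxymethoxy)phenyl]-5,9,13-trimethyltetradeca-4,8,12-trien-1-one | CC(C)=CCC/C(C)=C/CC/C(C)=C/CCC(=O)c1ccc(OCOC)cc1OCOC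
F2 | step 3 | sodium (1Z,4E,8E)-1-[2,4-bis(methoxymethoxy)phenyl]-5,9,13-trimethyltetradeca-1,4,8,12-tetraen-1-olate | [Na+].CC(C)=CCC/C(C)=C/CC/C(C)=C/C/C=C(\[O-])c1ccc(OCOC)cc1OCOC
F3 | step 3 | (2R,4E,8E)-1-[2,4-bis(methoxymethoxy)phenyl]-2-hydroxy-5,9,13-trimethyltetradeca-4,8,12-trien-1-one | CC(C)=CCC/C(C)=C/CC/C(C)=C/C[C@@H](O)C(=O)c1ccc(OCOC)cc1OCOC
F4 | step 2 | 1-(2,4-dihydroxyphenyl)ethan-1-one | CC(=O)c1ccc(O)cc1O
F5 | step 2 | trilithium 4-(1-oxidoethenyl)benzene-1,3-diolate | [Li+].[Li+].[Li+].C=C([O-])c1ccc([O-])cc1[O-]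
F6 | step 1 | 3-(3-hydroxyphenoxy)-3-oxopropanoic acid | OC(=O)CC(=O)Oc1cccc(O)c1
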